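In a one-step world target climbs until one charge has been consumed, so I set the two earlier runs side by side to see whether elm, the flask asked about, could be read that way.

| flask | solid substrate | partner | protic impurity | remark | time |
|---|---|---|---|---|---|
| elm | 0.072 M | 0.144 M | 1.44 mM | the very flask that is asked about, followed so far |  |
| cedar | 0.11 M | 0.144 M | 1.44 mM | run made earlier |  |
| flask | 0.072 M | 0.144 M | 1.44 mM |  | 8.0 min |

| run | time / min | target / % |
|---|---|---|
| elm | 0.417 | 8 |
| elm | 1.00 | 28 |
| elm | 2.00 | 52 |
| elm | 3.00 | 64 |
| cedar | 0.667 | 12 |
| cedar | 1.33 | 23 |
| cedar | 3.00 | 42 |
| cedar | 8.00 | 50 |

(readings scatter by 1.5 percentage points)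

- amount of target at 8.0 min, in percent of the solid substrate charged
- the change that raises the amount of target at 8.0 min, in percent of the solid substrate charged most ("none" if none brings more than 2 percentage points) (violet / grey / amber / none)
- amount of target at 8.0 min, in percent of the solid substrate charged, after violet

- violet: doubling the amount of partner, all else as stated
- grey: doubling the dissolution coefficient of the solid substrate, all else as stated
- amber: doubling the solubility of the solid substrate, all else as stated

- given per volume of solution although it is solid: solid substrate
- what was read earlier has a scatter of 1.5 percentage points, one standard deviation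
- at the start none of the solid substrate is in solution

I read the columns in concentration, not percent. At 3.00 min elm's 64 % of 0.072 M was 46.1 mM, and at 3.00 min cedar's 42 % of 0.11 M was 46.2 mM, equal within the scatter, although cedar held more solid. Cedar's last row then gave 50 % at 8.00 min, which I called the target ceiling, the concentration of target at which I took a run on 0.144 M of partner and 1.44 mM of protic impurity to go flat as long as its solid charge stands above that level: 55.0 mM, a reading carrying the scatter of 1.5 percentage points.

Cedar had gained 15.4 mM min⁻¹ over its first stretch but 1.76 mM min⁻¹ over its last, though by subtraction 89.0 mM of partner was not bound in target, so the one-step picture failed. The protic impurity, at 1.44 mM, was far less than that gap, so I set it aside as a small correction. Elm's charge stood above the ceiling, so I reckoned 76.4 % for elm. Both runs had the same partner charge, so I could put no size on violet.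

The forecast gave 76 %, chose amber and put violet at 92 %, holding that “The plateau scales with the initial rate”.

Elm gave 76.3 % at 8.0 min, and violet came out best at 98.9 %, a gain of 23 points against 13 points for amber.

    solid substrate ⇌ dissolved substrate, rate k1*(cs1 - [dissolved substrate]) while solid is left; crystals form when [dissolved substrate] > cs1 (solubility = 27.0 mM, k = 0.0430 s⁻¹)
    dissolved substrate + partner → target (k = 0.250 M⁻¹ s⁻¹)
    partner → side product (k = 0.00640 s⁻¹)
    partner + protic impurity → quenched reagent (k = 1.40 M⁻¹ s⁻¹)

Partner, elm's limiting reagent, had 0.488 % of its charge left at 8.00 min, while side product stood at 0.0869 M. Elm's target came to 54.9 mM, at the ceiling. For the neighbour flask with 0.18 M of solid substrate the ceiling gives 30.6 %, and that flask gave 31.1 %, with 54.0 % still solid.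

The runs stem from a simulated flask with constants of no real substance, noise included.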